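# Proposed total synthesis of dodoviscin J by carbene-catalysed benzoin closure of ring C

## Structural features

Dodoviscin J (18) is a 3-O-methylated flavonol in which ring A, a phloroglucinol-type benzene ring with free hydroxyls at C5 and C7, is fused through C4a and C8a to ring C, a γ-pyranone with the carbonyl at C4, a methoxy group at C3 and ring B bonded directly to C2. Ring B is a 1,3,4,5-tetrasubstituted benzene whose C4′ hydroxyl is flanked by a methoxy group (C3′) and a 3-methylbut-2-enyl chain (C5′). The target has no stereocentre and its trisubstituted alkene has no geometrical isomers, so the only stereochemistry in the plan is transient: the adjacent C2 and C3 of a chromanone intermediate, both of which become trigonal again. The fragile elements are the prenyl group beside a phenol (acid closes it to a 2,2-dimethylchroman; electrophilic halogen, hydrogenation and strong oxidants attack the alkene), the electron-rich polyphenol, and the enolisable carbonyl compounds met on the way. The real difficulty is differentiation rather than carbon count: five peripheral oxygens, of which exactly two are methylated and one of these (O3) sits on the pyranone, plus a regiodefined ortho-prenyl group that rules out harsh ring-forming conditions. The key step uses the 1,2-dioxygenation pattern C3(–O)–C4(=O) of ring C, in which both carbons are at the carbonyl oxidation level and are tied to ring A through O1–C2. The C3–C4 bond can therefore be made from two formyl groups by an acyl-anion (umpolung) addition that closes a six-membered ring.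

## Logic of the disconnections

**18 to 17.** The three acetal O–CH2 bonds at O5, O7 and O4′ are cut. The phenols must be masked through the hydride, periodinane, carbene/base and alkylation chemistry. This reduces a polyphenol problem to a single-hydroxyl problem. The forward step must use acid mild enough to spare the prenyl group next to the liberated 4′-hydroxyl.

**17 to 16.** The O–CH3 bond at C3 is cut. In 16 the C3 hydroxyl is the only free one, so methylation needs no selectivity. The demand is that no earlier step uncovers another hydroxyl.

**16 to 14 (through 15).** The C2=C3 unsaturation is removed in the retrosynthetic sense, exposing an α-hydroxy ketone, the retron of a benzoin addition. The forward oxidation must leave the alkene and the acetals alone. It erases C2 and C3 as stereocentres, so their configuration in 14 never needs to be controlled.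

**14 to 13.** The C3–C4 bond is cut. It joins two carbonyl-level carbons, so it is traced to two formyl groups, one of which reacts as an acyl anion. This opens ring C and leaves an acyclic ether. The forward step needs intramolecular cross-coupling to beat dimerisation, and tolerance of an enolisable aldehyde.

**13 to 12 to 11.** No skeletal bond is cut; both formyl groups are traced to primary alcohols and then to the ester and aldehyde of 11. No hydride will stop an ester at the aldehyde while sparing an aromatic aldehyde, so both are reduced and re-oxidised together. The forward pair must spare alkene and acetals and deliver 13 without purification stress.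

**11 to 10 and 8.** The O1–C2 ether bond is cut. This is the convergent point: a phenoxide meets a doubly activated (benzylic, α-carbonyl) secondary bromide. The base must be mild enough not to trigger aldol closure of the product.

**10 to 9.** Two acetal O–C bonds are cut. The hydroxyl next to the formyl group is hydrogen-bonded and less nucleophilic, so it stays free. The forward step needs controlled stoichiometry.

**8 to 6 (through 7) to 5.** The C–Br bond α to the ester is cut, then the acetal on O4′. Bromination is done on an enolate because a radical method would attack the prenyl group. The brominating agent must meet the enolate, not the alkene.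

**5 to 2 and 3 (through 4), and 2 to 1.** The aryl C5′–CH2 bond is cut at the earliest stage, on the cheapest material. The para position and one ortho position are blocked, so only one site is open. The ester O–CH3 bond is then cut to reach the acid. The forward prenylation must favour carbon over oxygen.

## Other disconnections considered

Alternative 1: The cut runs through C4–C4a and O1–C2. Phloroglucinol A1 and methyl 3-(3-bromo-4-hydroxy-5-methoxyphenyl)-2-methoxy-3-oxopropanoate A2 would be heated neat near 240 °C. C-acylation of A1 by the ester of A2, followed by cyclodehydration of a flanking phenol onto the aryl ketone (a Mentzer/Simonis-type chromone synthesis), would give the bromoflavone 2-(3-bromo-4-hydroxy-5-methoxyphenyl)-5,7-dihydroxy-3-methoxychromen-4-one A3. The prenyl group would then be introduced by cross-coupling of the aryl bromide of A3 with a prenyl–metal reagent (for instance with Pd(PPh3)4) to reach 18.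
- In its favour: A1 is symmetric, so ring A poses no regiochemical question. The C3 methoxy group arrives with A2, so no oxidation, no late methylation and no protecting groups on ring A are needed. The count of operations would be roughly half that of the chosen plan.
- Against it here: the temperature excludes the prenyl group, hence the bromine placeholder. It is also severe for an α-alkoxy β-keto ester such as A2 (retro-Claisen loss, coumarin-type closure as a competing mode). The final coupling would have to work on A3, an electron-rich, ortho-hydroxylated aryl bromide in an unprotected triphenol, with the usual linear/branched ambiguity of prenyl–metal reagents. Protection might be needed after all.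
- Comparison: on step economy and protecting-group economy Alternative 1 is the better plan, and in convergence it is equal. The chosen plan is better in mildness, in carrying the prenyl group from the first stage, and in placing its least certain step mid-route and not at the very end. Mechanistically it is a high-temperature electrophilic acylation against a room-temperature catalytic umpolung.

Alternative 2: The cut is C7–C8, so ring A is built last on a finished pyranone. The precursor would be methyl 3-{5-methoxy-6-[3-methoxy-4-(methoxymethoxy)-5-(3-methylbut-2-enyl)phenyl]-2-methyl-4-oxo-4H-pyran-3-yl}-3-oxopropanoate A4. With excess lithium diisopropylamide the vinylogous carbanion of the C-methyl group of A4 would attack the terminal ester (Claisen-type, six-membered). Enolisation would aromatise ring A to give the 4′-O-methoxymethyl ether of dodoviscin J A5.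
- In its favour: it mirrors the polyketide origin of ring A and delivers the 5- and 7-hydroxyls free. The prenyl group tolerates amide bases. From A5 only one deprotection would remain, against three operations after the key step of the chosen plan; on that count it is the better.
- Against it here: A4 is a γ-pyranone with four different substituents and has no obvious convergent access. Its preparation would plausibly be longer than the whole chosen route. The β-keto ester of A4 is deprotonated first, and its enolate deactivates the very ester that must be attacked. Several acidic sites compete.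
- Comparison: the final acid step is the same, so the two plans are equal there. Both form the ring by anionic C–C bond formation, but stoichiometric polyanion chemistry is less forgiving than a catalytic, near-neutral closure. Overall step economy should favour the chosen plan.

Alternative 3: The cut runs through O1–C8a and C4–C4a. On treatment with CsF, 3,5-bis(methoxymethoxy)-2-(trimethylsilyl)phenyl trifluoromethanesulfonate A6 would release 3,5-bis(methoxymethoxy)benzyne A7. The enolate oxygen of methyl 2-methoxy-3-[3-methoxy-4-(methoxymethoxy)-5-(3-methylbut-2-enyl)phenyl]-3-oxopropanoate A8 would add to A7 at the aryne carbon remote from the alkoxy group (C8a). The aryl anion formed at C4a would then acylate on the ester, giving the tris(methoxymethyl) ether A9, which is the same compound as 17.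
- In its favour: it is very convergent, runs under mild fluoride conditions that suit prenyl and acetals, and reaches the penultimate compound directly with no redox shuffling and no separate methylation. The regiochemistry of addition to a 3-alkoxyaryne such as A7 is dependable.
- Against it here: the enolate of A8 is ambident, and arynes normally take such enolates at carbon, which leads to acyl–alkylation (C–C insertion) and not to O-arylation and chromone closure. The aryl anion may also be quenched by the acidic keto ester A8. A6 itself needs about four steps.
- Comparison: in protecting-group strategy and final deprotection the two plans are equal. In convergence and in avoiding a labile dialdehyde Alternative 3 is the better. In the certainty of the pivotal chemoselectivity the chosen plan is stronger, because both regiochemical outcomes of its key step converge on one product. Total step counts should be similar.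

Key step: step 9

Remark on the chemistry: every intermediate carrying C2 as a stereocentre (8 and 11 to 15) is made as the racemate, which is harmless because C2 becomes trigonal in step 10. Ester 2 is also an article of commerce and could be bought, which would remove step 1.

## Route

Step 1
Reactants: 1 homovanillic acid [2-(4-hydroxy-3-methoxyphenyl)acetic acid]
Product: 2 methyl 2-(4-hydroxy-3-methoxyphenyl)acetate
Conditions: MeOH, H2SO4 (cat.), reflux
Reagents that add atoms: methanol, CO
Why: Fischer esterification driven by excess methanol; the phenol is untouched and the acid is masked for the phenoxide and enolate chemistry that follows.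

Step 2
Reactants: 2 methyl 2-(4-hydroxy-3-methoxyphenyl)acetate; 3 1-bromo-3-methylbut-2-ene
Product: 5 methyl 2-[4-hydroxy-3-methoxy-5-(3-methylbut-2-enyl)phenyl]acetate, via sodium phenoxide 4 (not isolated)
Conditions: NaH (1.0 equiv), toluene, 0 °C to rt; then 3, rt to 40 °C
Reagents that add atoms: none
Why: ortho-C-alkylation of a sodium phenoxide as a tight ion pair in a non-polar solvent, where the cation shields oxygen and the allylic bromide is delivered to the ortho carbon; C5 is the only free ortho/para position, so the regiochemistry is fixed. One equivalent of base deprotonates only the phenol, and the O-prenyl ether expected as by-product is separable.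

Step 3
Reactants: 5 methyl 2-[4-hydroxy-3-methoxy-5-(3-methylbut-2-enyl)phenyl]acetate
Product: 6 methyl 2-[3-methoxy-4-(methoxymethoxy)-5-(3-methylbut-2-enyl)phenyl]acetate
Conditions: MOMCl, iPr2NEt, CH2Cl2, 0 °C to 40 °C
Reagents that add atoms: chloromethyl methyl ether, COCCl
Why: Williamson-type alkylation of the hindered phenol to its methoxymethyl acetal; this group withstands amide base, hydride, periodinane, carbene/amidine and MeI/K2CO3 and leaves in the last step together with the two on ring A.

Step 4
Reactants: 6 methyl 2-[3-methoxy-4-(methoxymethoxy)-5-(3-methylbut-2-enyl)phenyl]acetate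
Product: 8 methyl 2-bromo-2-[3-methoxy-4-(methoxymethoxy)-5-(3-methylbut-2-enyl)phenyl]acetate (racemic), via lithium ester enolate 7 (not isolated)
Conditions: LiN(SiMe3)2, THF, −78 °C; enolate cannulated into NBS, THF, −78 °C
Reagents that add atoms: N-bromosuccinimide, O=C1CCC(=O)N1Br
Why: α-bromination of an ester enolate; at −78 °C the enolate is far more nucleophilic towards electrophilic bromine than the prenyl alkene, and inverse addition keeps it away from the product bromide. The new stereocentre is racemic and irrelevant; the activated benzylic bromide is used without chromatography.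

Step 5
Reactants: 9 2,4,6-trihydroxybenzaldehyde
Product: 10 2-hydroxy-4,6-bis(methoxymethoxy)benzaldehyde
Conditions: MOMCl (2.1 equiv), iPr2NEt, CH2Cl2, 0 °C to rt
Reagents that add atoms: chloromethyl methyl ether, COCCl
Why: chemoselective phenol alkylation; once one ortho hydroxyl and the para hydroxyl are capped, the remaining ortho hydroxyl is locked in a hydrogen bond to the formyl oxygen and reacts much more slowly, so it stays free for step 6.

Step 6
Reactants: 10 2-hydroxy-4,6-bis(methoxymethoxy)benzaldehyde; 8 methyl 2-bromo-2-[3-methoxy-4-(methoxymethoxy)-5-(3-methylbut-2-enyl)phenyl]acetate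
Product: 11 methyl 2-[2-formyl-3,5-bis(methoxymethoxy)phenoxy]-2-[3-methoxy-4-(methoxymethoxy)-5-(3-methylbut-2-enyl)phenyl]acetate (racemic)
Conditions: K2CO3, DMF, 0 °C to rt
Reagents that add atoms: none
Why: Williamson ether synthesis (SN2) at a secondary bromide activated by both the aryl ring and the ester, forming the O1–C2 bond. Mild carbonate at room temperature avoids the aldol closure of the product onto its own formyl group that stronger base or heat would promote.

Step 7
Reactants: 11 methyl 2-[2-formyl-3,5-bis(methoxymethoxy)phenoxy]-2-[3-methoxy-4-(methoxymethoxy)-5-(3-methylbut-2-enyl)phenyl]acetate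
Product: 12 2-[2-(hydroxymethyl)-3,5-bis(methoxymethoxy)phenoxy]-2-[3-methoxy-4-(methoxymethoxy)-5-(3-methylbut-2-enyl)phenyl]ethanol (racemic)
Conditions: LiAlH4, THF, 0 °C
Reagents that add atoms: none
Why: hydride reduction of ester and aldehyde to the two primary alcohols; acetals, aryl ethers and the isolated alkene are inert. Both carbonyls are taken down together because the ester cannot be stopped at the aldehyde in the presence of the aromatic formyl group.

Step 8
Reactants: 12 2-[2-(hydroxymethyl)-3,5-bis(methoxymethoxy)phenoxy]-2-[3-methoxy-4-(methoxymethoxy)-5-(3-methylbut-2-enyl)phenyl]ethanol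
Product: 13 2-[2-formyl-3,5-bis(methoxymethoxy)phenoxy]-2-[3-methoxy-4-(methoxymethoxy)-5-(3-methylbut-2-enyl)phenyl]acetaldehyde (racemic)
Conditions: Dess–Martin periodinane (2.5 equiv), NaHCO3, CH2Cl2, 0 °C to rt; filtered and used crude
Reagents that add atoms: none
Why: Dess–Martin oxidation of both primary alcohols stops at the aldehyde and is non-basic and buffered, which suits the acid-sensitive electron-rich benzylic alcohol, the acetals and the alkene. The enolisable α-aryloxy aldehyde is not purified but taken straight into step 9.

Step 9
Reactants: 13 2-[2-formyl-3,5-bis(methoxymethoxy)phenoxy]-2-[3-methoxy-4-(methoxymethoxy)-5-(3-methylbut-2-enyl)phenyl]acetaldehyde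
Product: 14 racemic trans-3-hydroxy-5,7-bis(methoxymethoxy)-2-[3-methoxy-4-(methoxymethoxy)-5-(3-methylbut-2-enyl)phenyl]chroman-4-one (2S,3S enantiomer drawn)
Conditions: 2-(pentafluorophenyl)-6,7-dihydro-5H-pyrrolo[2,1-c][1,2,4]triazol-2-ium tetrafluoroborate (15 mol%), DBU (12 mol%), toluene (0.02 M), rt, Ar
Reagents that add atoms: none
Why: Deprotonation of the triazolium salt gives the carbene, which adds to one formyl group of 13; proton transfer yields the Breslow intermediate, an acyl-anion equivalent, and this attacks the other, tethered formyl carbon, after which proton transfer and expulsion of the carbene leave the cyclic acyloin. The closest known reaction type is the azolium-catalysed intramolecular crossed benzoin cyclisation of O-tethered salicylaldehyde derivatives to 3-hydroxychroman-4-ones. Ring C closes in the 6-exo-trig mode, C3–C4 being the only skeletal bond formed. With the aromatic formyl group as donor 14 results directly; with the aliphatic one as donor the regioisomeric acyloin (hydroxyl at C4, ketone at C3) would result, which can drift to the aryl-conjugated ketone 14 through the enediol under the basic conditions and in any case gives the same dione in step 10. The new stereocentre C3 is set relative to C2 under thermodynamic control, since C3–H is enolisable: the 2,3-trans isomer with aryl and hydroxyl both equatorial on the half-chair should dominate, and the question is moot because step 10 flattens both centres. The step needs cyclisation to outrun intermolecular homo-benzoin, which the six-membered tether and high dilution secure. It also needs C–C bond formation to outrun base-induced enolisation and aldol closure of the α-aryloxy aldehyde and loss of aryloxide from the Breslow intermediate; the first is countered by using less amidine than azolium salt so that no free strong base remains, the second by the proximity of the acceptor carbonyl.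

Step 10
Reactants: 14 racemic trans-3-hydroxy-5,7-bis(methoxymethoxy)-2-[3-methoxy-4-(methoxymethoxy)-5-(3-methylbut-2-enyl)phenyl]chroman-4-one
Product: 16 3-hydroxy-5,7-bis(methoxymethoxy)-2-[3-methoxy-4-(methoxymethoxy)-5-(3-methylbut-2-enyl)phenyl]-4H-chromen-4-one, via chroman-3,4-dione 15 (not isolated)
Conditions: Dess–Martin periodinane (1.2 equiv), NaHCO3, CH2Cl2, 0 °C to rt
Reagents that add atoms: none
Why: Dess–Martin oxidation of the acyloin to the 1,2-dione, whose doubly activated C2–H enolises at once to the hydrogen-bonded 3-hydroxy-γ-pyranone. A buffered periodinane is preferred to iodine in hot DMSO because it generates no HI and needs no heat, both of which would endanger the acetals and the prenyl group.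

Step 11
Reactants: 16 3-hydroxy-5,7-bis(methoxymethoxy)-2-[3-methoxy-4-(methoxymethoxy)-5-(3-methylbut-2-enyl)phenyl]-4H-chromen-4-one
Product: 17 3-methoxy-5,7-bis(methoxymethoxy)-2-[3-methoxy-4-(methoxymethoxy)-5-(3-methylbut-2-enyl)phenyl]-4H-chromen-4-one
Conditions: MeI, K2CO3, acetone, 50 °C
Reagents that add atoms: iodomethane, CI
Why: Williamson O-methylation of the acidic C3 enol hydroxyl, the only free hydroxyl in the molecule, so no selectivity question arises.

Step 12
Reactants: 17 3-methoxy-5,7-bis(methoxymethoxy)-2-[3-methoxy-4-(methoxymethoxy)-5-(3-methylbut-2-enyl)phenyl]-4H-chromen-4-one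
Product: 18 dodoviscin J [5,7-dihydroxy-2-[4-hydroxy-3-methoxy-5-(3-methylbut-2-enyl)phenyl]-3-methoxy-4H-chromen-4-one]
Conditions: HCl (1.25 M in MeOH), 40 °C, stopped at full conversion
Reagents that add atoms: none
Why: acid-catalysed transacetalisation of the three aryl methoxymethyl ethers to methanol, a standard unmasking for prenylated flavonoids; aryl methyl ethers are stable. Moderate temperature and short exposure keep the ortho-prenyl phenol from cyclising.

## Compound list

1 | homovanillic acid, 2-(4-hydroxy-3-methoxyphenyl)acetic acid | COc1cc(CC(=O)O)ccc1O | starting material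
2 | methyl 2-(4-hydroxy-3-methoxyphenyl)acetate | COC(=O)Cc1ccc(O)c(OC)c1 | intermediate
3 | 1-bromo-3-methylbut-2-ene | CC(C)=CCBr | starting material
4 | sodium 2-methoxy-4-(2-methoxy-2-oxoethyl)phenoxide | [Na+].[O-]c1ccc(CC(=O)OC)cc1OC | intermediate
5 | methyl 2-[4-hydroxy-3-methoxy-5-(3-methylbut-2-enyl)phenyl]acetate | COC(=O)Cc1cc(OC)c(O)c(CC=C(C)C)c1 | intermediate
6 | methyl 2-[3-methoxy-4-(methoxymethoxy)-5-(3-methylbut-2-enyl)phenyl]acetate | COC(=O)Cc1cc(OC)c(OCOC)c(CC=C(C)C)c1 | intermediate
7 | lithium enolate of 6 (enolate geometry not defined) | [Li+].[O-]C(OC)=Cc1cc(OC)c(OCOC)c(CC=C(C)C)c1 | intermediate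
8 | methyl 2-bromo-2-[3-methoxy-4-(methoxymethoxy)-5-(3-methylbut-2-enyl)phenyl]acetate (racemic) | COC(=O)C(Br)c1cc(OC)c(OCOC)c(CC=C(C)C)c1 | intermediate
9 | 2,4,6-trihydroxybenzaldehyde | O=Cc1c(O)cc(O)cc1O | starting material
10 | 2-hydroxy-4,6-bis(methoxymethoxy)benzaldehyde | COCOc1cc(O)c(C=O)c(OCOC)c1 | intermediate
11 | methyl 2-[2-formyl-3,5-bis(methoxymethoxy)phenoxy]-2-[3-methoxy-4-(methoxymethoxy)-5-(3-methylbut-2-enyl)phenyl]acetate (racemic) | COC(=O)C(Oc1cc(OCOC)cc(OCOC)c1C=O)c1cc(OC)c(OCOC)c(CC=C(C)C)c1 | intermediate
12 | 2-[2-(hydroxymethyl)-3,5-bis(methoxymethoxy)phenoxy]-2-[3-methoxy-4-(methoxymethoxy)-5-(3-methylbut-2-enyl)phenyl]ethanol (racemic) | OCC(Oc1cc(OCOC)cc(OCOC)c1CO)c1cc(OC)c(OCOC)c(CC=C(C)C)c1 | intermediate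
13 | 2-[2-formyl-3,5-bis(methoxymethoxy)phenoxy]-2-[3-methoxy-4-(methoxymethoxy)-5-(3-methylbut-2-enyl)phenyl]acetaldehyde (racemic) | O=CC(Oc1cc(OCOC)cc(OCOC)c1C=O)c1cc(OC)c(OCOC)c(CC=C(C)C)c1 | intermediate
14 | racemic trans-3-hydroxy-5,7-bis(methoxymethoxy)-2-[3-methoxy-4-(methoxymethoxy)-5-(3-methylbut-2-enyl)phenyl]chroman-4-one (2S,3S enantiomer drawn) | O=C1[C@@H](O)[C@H](c3cc(OC)c(OCOC)c(CC=C(C)C)c3)Oc2cc(OCOC)cc(OCOC)c21 | intermediate
15 | 5,7-bis(methoxymethoxy)-2-[3-methoxy-4-(methoxymethoxy)-5-(3-methylbut-2-enyl)phenyl]chroman-3,4-dione (racemic) | O=C1C(=O)C(c3cc(OC)c(OCOC)c(CC=C(C)C)c3)Oc2cc(OCOC)cc(OCOC)c21 | intermediate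
16 | 3-hydroxy-5,7-bis(methoxymethoxy)-2-[3-methoxy-4-(methoxymethoxy)-5-(3-methylbut-2-enyl)phenyl]-4H-chromen-4-one | O=c1c(O)c(-c3cc(OC)c(OCOC)c(CC=C(C)C)c3)oc2cc(OCOC)cc(OCOC)c12 | intermediate
17 | 3-methoxy-5,7-bis(methoxymethoxy)-2-[3-methoxy-4-(methoxymethoxy)-5-(3-methylbut-2-enyl)phenyl]-4H-chromen-4-one | O=c1c(OC)c(-c3cc(OC)c(OCOC)c(CC=C(C)C)c3)oc2cc(OCOC)cc(OCOC)c12 | intermediate
18 | dodoviscin J, 5,7-dihydroxy-2-[4-hydroxy-3-methoxy-5-(3-methylbut-2-enyl)phenyl]-3-methoxy-4H-chromen-4-one | COc1cc(-c2oc3cc(O)cc(O)c3c(=O)c2OC)cc(CC=C(C)C)c1O | target

## Step count and least certain steps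

Total step count: 12.
Longest linear sequence: 11 steps (1 to 18 through steps 1 to 4 and 6 to 12); step 5 is a one-step branch.

**Step 9 (key step).** The most likely failure is diversion of the carbene chemistry away from C–C bond formation.
- The Breslow intermediate on the aliphatic formyl group can expel the α-aryloxide, an internal redox path that ends in acyl transfer.
- The enolisable α-aryloxy aldehyde can close by a base-induced 5-exo aldol onto the aromatic formyl group.
- Carbene addition to the di-ortho-oxygenated, electron-rich aromatic aldehyde is slow.
- The tendency of 13 to enolise and autoxidise adds to this, which is why it is made and consumed without purification.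

The fallback sets out from 13 and returns at 16, replacing carbene umpolung by reductive umpolung. SmI2 (2.2 equiv) in THF at −78 °C should effect a ketyl–carbonyl pinacol cyclisation without any base, giving 5,7-bis(methoxymethoxy)-2-[3-methoxy-4-(methoxymethoxy)-5-(3-methylbut-2-enyl)phenyl]chroman-3,4-diol F1 as a mixture of diastereomers. Swern oxidation of both carbinols of F1 (DMSO, (COCl)2, CH2Cl2, −78 °C, then Et3N) should then give dione 15 and, by tautomerisation, 16, so that step 10 is no longer needed.

**Step 2.** The most likely failure is O-alkylation of the phenoxide in place of ortho-C-alkylation, since the carbon/oxygen partition of ambident phenoxides depends on ion pairing and is rarely complete. The fallback sets out from 2 and returns at 5, building the side chain by sigmatropic transfer and metathesis. Allyl bromide and K2CO3 in acetone give methyl 2-[3-methoxy-4-(prop-2-enyloxy)phenyl]acetate F2. Aromatic Claisen rearrangement near 200 °C moves the allyl group to the only free ortho carbon, giving methyl 2-[4-hydroxy-3-methoxy-5-(prop-2-enyl)phenyl]acetate F3. Cross-metathesis of F3 with excess 2-methyl-2-butene and the second-generation Grubbs catalyst (H2IMes)(PCy3)Cl2Ru=CHPh in CH2Cl2 at 40 °C converts the allyl into the prenyl group of 5.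

**Step 4.** The most likely failures are attack of the electrophilic bromine source on the prenyl alkene, coupling of the enolate with the bromide already formed, and solvolytic loss of the activated benzylic bromide on handling. The fallback sets out from 6 and returns at 11; it also bypasses the base-mediated step 6. Enolate hydroxylation (KN(SiMe3)2, THF, −78 °C, then 2-(phenylsulfonyl)-3-phenyloxaziridine) gives methyl 2-hydroxy-2-[3-methoxy-4-(methoxymethoxy)-5-(3-methylbut-2-enyl)phenyl]acetate F4 as the racemate. A Mitsunobu reaction of F4 with phenol 10 (PPh3, diisopropyl azodicarboxylate, THF, 0 °C to rt) forms the O1–C2 bond of 11 under neutral conditions.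

**Step 12.** The most likely failure is acid-catalysed addition of the freed 4′-hydroxyl to the protonated prenyl alkene (chroman ring closure), or hydrochlorination of the alkene, competing with the slower cleavage of the hindered 4′-acetal. The fallback sets out from 17 and returns at 18, exchanging the acetals for silyl ethers under non-protic conditions. Me3SiOTf with 2,2′-bipyridyl in MeCN at 0 °C should convert the three aryl methoxymethyl ethers into 3-methoxy-2-[3-methoxy-5-(3-methylbut-2-enyl)-4-(trimethylsilyloxy)phenyl]-5,7-bis(trimethylsilyloxy)-4H-chromen-4-one F5. Addition of water at neutral pH hydrolyses F5 to 18 without exposing the prenyl phenol to Brønsted acid.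

## Further compounds

F1 | step 9 | 5,7-bis(methoxymethoxy)-2-[3-methoxy-4-(methoxymethoxy)-5-(3-methylbut-2-enyl)phenyl]chroman-3,4-diol (racemic mixture of diastereomers) | OC1C(O)C(c3cc(OC)c(OCOC)c(CC=C(C)C)c3)Oc2cc(OCOC)cc(OCOC)c21
F2 | step 2 | methyl 2-[3-methoxy-4-(prop-2-enyloxy)phenyl]acetate | COC(=O)Cc1ccc(OCC=C)c(OC)c1
F3 | step 2 | methyl 2-[4-hydroxy-3-methoxy-5-(prop-2-enyl)phenyl]acetate | COC(=O)Cc1cc(OC)c(O)c(CC=C)c1
F4 | step 4 | methyl 2-hydroxy-2-[3-methoxy-4-(methoxymethoxy)-5-(3-methylbut-2-enyl)phenyl]acetate (racemic) | COC(=O)C(O)c1cc(OC)c(OCOC)c(CC=C(C)C)c1
F5 | step 12 | 3-methoxy-2-[3-methoxy-5-(3-methylbut-2-enyl)-4-(trimethylsilyloxy)phenyl]-5,7-bis(trimethylsilyloxy)-4H-chromen-4-one | O=c1c(OC)c(-c3cc(OC)c(O[Si](C)(C)C)c(CC=C(C)C)c3)oc2cc(O[Si](C)(C)C)cc(O[Si](C)(C)C)c12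
A1 | alternative 1 | phloroglucinol, benzene-1,3,5-triol | Oc1cc(O)cc(O)c1
A2 | alternative 1 | methyl 3-(3-bromo-4-hydroxy-5-methoxyphenyl)-2-methoxy-3-oxopropanoate (racemic) | COC(=O)C(OC)C(=O)c1cc(OC)c(O)c(Br)c1
A3 | alternative 1 | 2-(3-bromo-4-hydroxy-5-methoxyphenyl)-5,7-dihydroxy-3-methoxychromen-4-one | O=c1c(OC)c(-c3cc(OC)c(O)c(Br)c3)oc2cc(O)cc(O)c12
A4 | alternative 2 | methyl 3-{5-methoxy-6-[3-methoxy-4-(methoxymethoxy)-5-(3-methylbut-2-enyl)phenyl]-2-methyl-4-oxo-4H-pyran-3-yl}-3-oxopropanoate | COC(=O)CC(=O)c1c(C)oc(-c2cc(OC)c(OCOC)c(CC=C(C)C)c2)c(OC)c1=O
A5 | alternative 2 | 4′-O-methoxymethyl ether of dodoviscin J, 5,7-dihydroxy-3-methoxy-2-[3-methoxy-4-(methoxymethoxy)-5-(3-methylbut-2-enyl)phenyl]-4H-chromen-4-one | O=c1c(OC)c(-c3cc(OC)c(OCOC)c(CC=C(C)C)c3)oc2cc(O)cc(O)c12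
A6 | alternative 3 | 3,5-bis(methoxymethoxy)-2-(trimethylsilyl)phenyl trifluoromethanesulfonate | COCOc1cc(OCOC)c([Si](C)(C)C)c(OS(=O)(=O)C(F)(F)F)c1
A7 | alternative 3 | 3,5-bis(methoxymethoxy)benzyne | C1#CC(OCOC)=CC(OCOC)=C1
A8 | alternative 3 | methyl 2-methoxy-3-[3-methoxy-4-(methoxymethoxy)-5-(3-methylbut-2-enyl)phenyl]-3-oxopropanoate (racemic) | COC(=O)C(OC)C(=O)c1cc(OC)c(OCOC)c(CC=C(C)C)c1
A9 | alternative 3 | tris(methoxymethyl) ether of dodoviscin J, identical with 17 | O=c1c(OC)c(-c3cc(OC)c(OCOC)c(CC=C(C)C)c3)oc2cc(OCOC)cc(OCOC)c12
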